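Late in the delta run X is nearly gone, 0.8 % at 8.00 h, yet [Q] keeps falling, from 86.0 % then to 74.8 % at 20.0 h. From this I read the one quantity I carry, the first-order loss constant of Q, which is the logarithm of the ratio of two late readings of [Q] divided by the time between them: 0.0116 /h. As a reading it carries the scatter, and it gives Q a half-life of about 59.6 h.

common to all: X 0.50 M
- theta: L 1.4 equiv (in portions, 2); run made earlier; portions every 12 h
- delta: L 3.5 equiv (in portions, 2); run made earlier; portions every 12 h
- amber: L 1.05 equiv (in portions, 2); the portions of L follow each other after 12 h, the first at the start; time 25 h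
- red: L 3.20 equiv; everything together at the start; time 25 h

| run | time / h | Q / % | X / % |
|---|---|---|---|
| theta | 1.33 | 43.5 | 52.8 |
| theta | 2.00 | 54.6 | 40.4 |
| theta | 3.00 | 61.5 | 32.8 |
| theta | 5.00 | 64.0 | 24.3 |
| theta | 8.00 | 63.6 | 21.9 |
| theta | 12.0 | 57.3 | 19.1 |
| theta | 20.0 | 73.2 | 0 |
| delta | 1.33 | 63.9 | 33.6 |
| delta | 2.00 | 78.1 | 18.7 |
| delta | 3.00 | 84.4 | 8.8 |
| delta | 5.00 | 88.4 | 2.7 |
| delta | 8.00 | 86.0 | 0.8 |
| delta | 12.0 | 83.9 | 0.1 |
| delta | 20.0 | 74.8 | 0.5 |

(scatter of a reading: 1 percentage point)

* which one finishes higher in amount of Q, in percent of the X charged ("neither" within 2 percentage points) (amber / red / neither)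
* amount of Q at the end, in percent of the X charged, amber
* amount of Q at the end, in percent of the X charged, red

Red looks nearly like delta, but it gets its 3.20 equiv at the start, while delta's first portion is 1.75 equiv. In delta, X had nearly gone by 8.00 h, far sooner than that half-life, so I expect red to spend X early too and then simply age. Red should therefore stand where delta stood at 20.0 h, eroded for the extra hours: 70.6 %. Theta reads 0 % X at 20.0 h, and the same reckoning carries its Q reading to 69.1 %. Amber resembles theta but gets less L, 1.05 equiv against 1.4 equiv, so I place amber below that figure. I commit to red, with a gap of 1.5 percentage points plus whatever amber's smaller charge costs.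

The forecast gives red, with 66 % for amber and 71 % for red: “Red is probably higher, though not by much.” The flask gives red, with 64.0 % for amber and 69.7 % for red.

    X + L → Q, rate k1*[X]*[L]^0.5 (k = 1.00 /M^0.5/h)
    Q → Z (k = 0.0140 /h)
    X ⇌ G (K = 11.0, k = 0.0290 /h)
    2 X → J (k = 6.10 × 10⁻⁵ /M/h)

In amber at 25.0 h, Q is made at 0.117 of the rate at which it is used up, each step taken net. X stands at 0.316 % in amber there, and the step from Q to Z, taken by itself, gives Q a half-life of 50 h. Reading amber later, at 2.5 d, is a case for the loss constant: 64.0 % of Q eroded over the extra time gives 42.6 %. Amber computed at that time holds 40.4 % of Q.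

Readings and results are calculated for an exercise.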